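**Retrosynthetic overview**

1. The target (nostoxanthin mono-3-sulfate) comes from sulfation of the single free C3'-OH of a tris-TBS-protected nostoxanthin; the C40 polyene is assembled by two Wittig reactions, C15 (ring A) + C10 dialdehyde + C15 (ring B).
2. Each C15 phosphonium salt comes from a ring enol triflate by Stille coupling with a C5 dienylstannane; both triflates derive from one enantiopure trans-diol, (4R,5R)-4,5-dihydroxy-2,6,6-trimethylcyclohex-2-enone, silylated in two patterns (ring A: bis-TBS; ring B: 3-O-TES, 2-O-TBS).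
3. The diol comes from Jacobsen epoxidation of the γ,δ-cis-alkene of achiral 2,6,6-trimethylcyclohexa-2,4-dienone, followed by anti opening at the allylic carbon.
4. Key disconnection: the dienone is split into an isobutyraldehyde enamine (C1–C2) and the vinylketene from tigloyl chloride (C3–C6), joined through C6–C1 (acylation) and C2–C3 (vinylogous Mannich). This is the only carbocycle-forming step and supplies both end groups; the oxirane of step 3 is temporary and is opened in step 4.
5. Enabling feature: in each cyclohexene end group the quaternary gem-dimethyl carbon C1 lies between the chain-bearing sp2 carbon C6 and the carbinol carbon C2. The C1–C2 pair is therefore an isobutyraldehyde unit (nucleophilic α-carbon, electrophilic carbonyl carbon) bridging the acyl carbon C6 and the γ-carbon C3 of a 2-methylbut-2-enoyl unit C3–C4–C5(CH3)–C6, and the trans-2,3-diol is the latent form of the C2=C3 alkene left by this annulation.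

Key step: step 2

**Remarks on the chemistry**

- Ring atoms are numbered as in carotenoids: C1 (CMe2), C2 and C3 (carbinol carbons), C4 (CH2), C5 (methyl-bearing sp2 carbon), C6 (sp2 carbon bearing the polyene). Ring A is the unsulfated end group; ring B (primed numbers) is the sulfated one. Ring intermediates are named as cyclohexenones, in which C4 and C5 are carotenoid C3 and C2.
- Assumption: the target is drawn as the free hydrogen sulfate, so it is liberated from its pyridinium salt by cation exchange in the last step; it would be stored as a salt.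
- The Wittig steps are expected to give E/Z mixtures at the new double bond, which are equilibrated to the all-E isomer.

**Route**

Step 1
Reactants: 1 isobutyraldehyde; 2 pyrrolidine
Product: 3 1-(2-methylprop-1-en-1-yl)pyrrolidine
Conditions: cyclohexane, reflux, water separator; distillation
Reagents that add atoms: none
Why: Enamine formation from an α-branched aldehyde and a secondary amine is driven by azeotropic removal of water and creates no stereocentre.

Step 2
Reactants: 3 1-(2-methylprop-1-en-1-yl)pyrrolidine; 4 tigloyl chloride [(E)-2-methylbut-2-enoyl chloride]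
Product: 7 2,6,6-trimethylcyclohexa-2,4-dien-1-one, via vinylketene 5 (not isolated), via amino enone 6 (not isolated)
Conditions: Et3N (2.2 equiv), toluene, 0 °C to rt, 4 added over 4 h; then AcOH, 80 °C
Reagents that add atoms: none
Why: Proposed new method: triethylamine dehydrochlorinates 4 through its γ-methyl group to the vinylketene 5, the nucleophilic CMe2 carbon of enamine 3 adds to the ketene carbon (C6–C1 bond), and the resulting iminium/dienolate zwitterion closes through the dienolate γ-carbon onto the iminium carbon (C2–C3 bond, vinylogous Mannich) to amino enone 6, which loses pyrrolidine on warming with acetic acid by a vinylogous E1cB elimination to give the linearly conjugated dienone 7. The closest known reactions are the ketene–enamine [2+2] cycloaddition that gives 3-aminocyclobutanones through the same zwitterion (isobutyraldehyde enamines being classical partners), the trapping of vinylketenes made from crotonyl-type chlorides and triethylamine in Staudinger reactions, and the Stork C-acylation of aldehyde enamines; the new element is capture of the zwitterion at the γ-carbon to form a six-membered ring. The cyclohexenone ring closes in a 6-(enolendo)-exo-trig mode, formally a stepwise [4+2] between the four carbons of the vinylketene and the enamine C=C. No stereocentre survives, since the amine-bearing carbon of 6 is transient and 7 is achiral, so all stereochemistry is deferred to step 3. The step needs attack at the ketene carbon and not conjugate addition, which the α- and β-methyl groups of 4 and its slow addition into triethylamine should secure, and it needs γ- over α-closure, which is expected because the α-closure product is a donor–acceptor 3-aminocyclobutanone with two adjacent quaternary carbons that should reopen to the zwitterion, whereas γ-closure is followed by irreversible amine loss. Diels–Alder dimerisation of 7 should be slowed by its 2- and 6-substituents, and 7 is used without storage.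

Step 3
Reactants: 7 2,6,6-trimethylcyclohexa-2,4-dien-1-one
Product: 8 (4S,5R)-4,5-epoxy-2,6,6-trimethylcyclohex-2-en-1-one [(1R,6S)-2,2,4-trimethyl-7-oxabicyclo[4.1.0]hept-4-en-3-one]
Conditions: chloro[(S,S)-N,N'-bis(3,5-di-tert-butylsalicylidene)cyclohexane-1,2-diaminato]manganese [(S,S)-(salen)MnCl, 5 mol%], NMO, mCPBA, CH2Cl2, −78 °C
Reagents that add atoms: mCPBA, O=C(OO)c1cccc(Cl)c1
Why: In this Jacobsen epoxidation the electrophilic oxo-manganese species should select the electron-richer γ,δ-cis-alkene, which is flanked by the quaternary carbon exactly as in a 2,2-dimethylchromene, over the electron-poor α,β-alkene, and the (S,S)-ligand is chosen by analogy with the chromene series to deliver oxygen to the face that makes C5 R and C4 S (the sense of induction is to be confirmed and the (R,R)-catalyst used if it proves opposite), while the low-temperature peracid variant avoids hypochlorite, which could epoxidise the enone by conjugate addition.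

Step 4
Reactants: 8 (4S,5R)-4,5-epoxy-2,6,6-trimethylcyclohex-2-en-1-one
Product: 9 (4R,5R)-4,5-dihydroxy-2,6,6-trimethylcyclohex-2-en-1-one
Conditions: HClO4 (cat.), THF/H2O, 0 °C
Reagents that add atoms: water, O
Why: In this acid-catalysed anti hydrolysis of a vinyl epoxide, water should enter with inversion at the allylic C4 because C5 is neopentyl, so C5 keeps its configuration and the trans-(4R,5R)-diol results (attack at C5 would give the enantiomer, so this regioselectivity carries the enantiomeric purity), and the β-hydroxy ketone is kept away from base to avoid retro-aldol opening.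

Step 5
Reactants: 9 (4R,5R)-4,5-dihydroxy-2,6,6-trimethylcyclohex-2-en-1-one
Product: 10 (4R,5R)-4,5-bis(tert-butyldimethylsilyloxy)-2,6,6-trimethylcyclohex-2-en-1-one
Conditions: TBSOTf (2.5 equiv), 2,6-lutidine, CH2Cl2, 0 °C to rt
Reagents that add atoms: tert-butyldimethylsilyl trifluoromethanesulfonate, CC(C)(C)[Si](C)(C)OS(=O)(=O)C(F)(F)F
Why: Silyl ether formation with the silyl triflate is reactive enough for the neopentyl C5 hydroxyl and touches no stereocentre.

Step 6
Reactants: 10 (4R,5R)-4,5-bis(tert-butyldimethylsilyloxy)-2,6,6-trimethylcyclohex-2-en-1-one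
Product: 12 (4R,5R)-4,5-bis(tert-butyldimethylsilyloxy)-2,6,6-trimethylcyclohex-1-en-1-yl trifluoromethanesulfonate, via lithium enolate 11 (not isolated)
Conditions: LiBH(s-Bu)3 (L-Selectride), THF, −78 °C; then PhNTf2, −78 to 0 °C
Reagents that add atoms: N-phenylbis(trifluoromethanesulfonimide), O=S(=O)(N(c1ccccc1)S(=O)(=O)C(F)(F)F)C(F)(F)F
Why: Conjugate hydride reduction of the α-methyl enone by the bulky borohydride (1,2-attack being blocked by the flanking quaternary carbon) followed by O-triflation of the regiodefined enolate gives the tetrasubstituted enol triflate with the C5=C6 alkene in place, and no new stereocentre arises because the former α-carbon stays sp2.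

Step 7
Reactants: 13 (E)-3-methylpent-2-en-4-yn-1-ol
Product: 14 (2E,4E)-3-methyl-5-(tributylstannyl)penta-2,4-dien-1-ol
Conditions: Bu3SnH, PdCl2(PPh3)2 (2 mol%), THF, 0 °C to rt; chromatography
Reagents that add atoms: tributyltin hydride, CCCC[SnH](CCCC)CCCC
Why: Palladium-catalysed syn-hydrostannation of the terminal alkyne should place tin on the terminal carbon, the internal position being shielded by the branched alkenyl group, and give the (E)-alkenylstannane.

Step 8
Reactants: 12 ring A enol triflate; 14 (2E,4E)-3-methyl-5-(tributylstannyl)penta-2,4-dien-1-ol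
Product: 15 (2E,4E)-5-[(4R,5R)-4,5-bis(tert-butyldimethylsilyloxy)-2,6,6-trimethylcyclohex-1-en-1-yl]-3-methylpenta-2,4-dien-1-ol
Conditions: Pd2(dba)3 (5 mol%), AsPh3, LiCl, NMP, 60 °C
Reagents that add atoms: none
Why: Stille coupling of the enol triflate with the (E)-dienylstannane proceeds with retention of both alkene geometries, the weakly bound arsine ligand and chloride being the usual means of speeding transmetalation at hindered triflates.

Step 9
Reactants: 15 ring A C15 dienol
Product: 17 [(2E,4E)-5-[(4R,5R)-4,5-bis(tert-butyldimethylsilyloxy)-2,6,6-trimethylcyclohex-1-en-1-yl]-3-methylpenta-2,4-dien-1-yl]triphenylphosphonium bromide, via allylic bromide 16 (not isolated)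
Conditions: CBr4, PPh3, CH2Cl2, 0 °C; then PPh3, rt
Reagents that add atoms: carbon tetrabromide, BrC(Br)(Br)Br; triphenylphosphine, c1ccc(cc1)P(c1ccccc1)c1ccccc1
Why: Appel bromination of the primary allylic alcohol under neutral conditions, which the silyl ethers survive, followed by SN2 quaternisation of triphenylphosphine by the allylic bromide gives the phosphonium salt.

Step 10
Reactants: 17 ring A C15 phosphonium bromide; 18 (2E,4E,6E)-2,7-dimethylocta-2,4,6-trienedial
Product: 20 (2E,4E,6E,8E,10E,12E)-13-[(4R,5R)-4,5-bis(tert-butyldimethylsilyloxy)-2,6,6-trimethylcyclohex-1-en-1-yl]-2,7,11-trimethyltrideca-2,4,6,8,10,12-hexaenal (C25 aldehyde), via ylide 19 (not isolated)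
Conditions: NaOMe, MeOH/CH2Cl2, 0 °C to rt, 18 (3 equiv); then I2 (cat.), hexane, daylight
Reagents that add atoms: none
Why: The Wittig reaction of the semi-stabilised allylic ylide with an excess of the symmetrical dialdehyde should stop at mono-olefination, and the (Z)-isomer at the new double bond is equilibrated to the (E)-isomer.

Step 11
Reactants: 9 (4R,5R)-4,5-dihydroxy-2,6,6-trimethylcyclohex-2-en-1-one
Product: 21 (4R,5R)-5-hydroxy-2,6,6-trimethyl-4-(triethylsilyloxy)cyclohex-2-en-1-one
Conditions: TESCl (1.05 equiv), imidazole, CH2Cl2, −40 °C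
Reagents that add atoms: chlorotriethylsilane, CC[Si](Cl)(CC)CC
Why: Under kinetic control the allylic C4 hydroxyl is far more accessible than the neopentyl C5 hydroxyl, so one equivalent of silyl chloride at low temperature should give the 4-O-triethylsilyl ether.

Step 12
Reactants: 21 (4R,5R)-5-hydroxy-2,6,6-trimethyl-4-(triethylsilyloxy)cyclohex-2-en-1-one
Product: 22 (4R,5R)-5-(tert-butyldimethylsilyloxy)-2,6,6-trimethyl-4-(triethylsilyloxy)cyclohex-2-en-1-one
Conditions: TBSOTf, 2,6-lutidine, CH2Cl2, −20 to 0 °C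
Reagents that add atoms: tert-butyldimethylsilyl trifluoromethanesulfonate, CC(C)(C)[Si](C)(C)OS(=O)(=O)C(F)(F)F
Why: Silylation of the hindered hydroxyl with the silyl triflate and a non-nucleophilic base forms no alkoxide, so the triethylsilyl group should neither migrate nor be lost.

Step 13
Reactants: 22 (4R,5R)-5-(tert-butyldimethylsilyloxy)-2,6,6-trimethyl-4-(triethylsilyloxy)cyclohex-2-en-1-one
Product: 24 (4R,5R)-5-(tert-butyldimethylsilyloxy)-2,6,6-trimethyl-4-(triethylsilyloxy)cyclohex-1-en-1-yl trifluoromethanesulfonate, via lithium enolate 23 (not isolated)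
Conditions: LiBH(s-Bu)3 (L-Selectride), THF, −78 °C; then PhNTf2, −78 to 0 °C
Reagents that add atoms: N-phenylbis(trifluoromethanesulfonimide), O=S(=O)(N(c1ccccc1)S(=O)(=O)C(F)(F)F)C(F)(F)F
Why: Conjugate reduction and enolate O-triflation as in step 6 give the ring B enol triflate without touching the stereocentres.

Step 14
Reactants: 24 ring B enol triflate; 14 (2E,4E)-3-methyl-5-(tributylstannyl)penta-2,4-dien-1-ol
Product: 25 (2E,4E)-5-[(4R,5R)-5-(tert-butyldimethylsilyloxy)-2,6,6-trimethyl-4-(triethylsilyloxy)cyclohex-1-en-1-yl]-3-methylpenta-2,4-dien-1-ol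
Conditions: Pd2(dba)3 (5 mol%), AsPh3, LiCl, NMP, 60 °C
Reagents that add atoms: none
Why: Stille coupling as in step 8 proceeds with retention of alkene geometry.

Step 15
Reactants: 25 ring B C15 dienol
Product: 27 [(2E,4E)-5-[(4R,5R)-5-(tert-butyldimethylsilyloxy)-2,6,6-trimethyl-4-(triethylsilyloxy)cyclohex-1-en-1-yl]-3-methylpenta-2,4-dien-1-yl]triphenylphosphonium bromide, via allylic bromide 26 (not isolated)
Conditions: CBr4, PPh3, CH2Cl2, 0 °C; then PPh3, rt
Reagents that add atoms: carbon tetrabromide, BrC(Br)(Br)Br; triphenylphosphine, c1ccc(cc1)P(c1ccccc1)c1ccccc1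
Why: Appel bromination and phosphine quaternisation as in step 9 are neutral enough for the acid-labile triethylsilyl ether.

Step 16
Reactants: 20 C25 aldehyde; 27 ring B C15 phosphonium bromide
Product: 29 (2R,3R,2'R,3'R)-2,3,2'-tris(tert-butyldimethylsilyloxy)-3'-(triethylsilyloxy)-β,β-carotene, via ylide 28 (not isolated)
Conditions: NaOMe, MeOH/CH2Cl2, rt, dark; then I2 (cat.), hexane/CH2Cl2, daylight
Reagents that add atoms: none
Why: The Wittig reaction of the allylic ylide with the polyenal closes the C40 chain, and equilibration gives the all-E polyene.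

Step 17
Reactants: 29 (2R,3R,2'R,3'R)-2,3,2'-tris(tert-butyldimethylsilyloxy)-3'-(triethylsilyloxy)-β,β-carotene
Product: 30 (2R,3R,2'R,3'R)-2,3,2'-tris(tert-butyldimethylsilyloxy)-β,β-caroten-3'-ol
Conditions: PPTS (cat.), MeOH/CH2Cl2, 0 °C, dark
Reagents that add atoms: none
Why: Mild acid-catalysed methanolysis cleaves the triethylsilyl ether much faster than the three tert-butyldimethylsilyl ethers and so frees only the C3' hydroxyl.

Step 18
Reactants: 30 (2R,3R,2'R,3'R)-2,3,2'-tris(tert-butyldimethylsilyloxy)-β,β-caroten-3'-ol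
Product: 31 pyridinium (2R,3R,2'R,3'R)-2,3,2'-tris(tert-butyldimethylsilyloxy)-β,β-caroten-3'-yl sulfate
Conditions: SO3·pyridine (5 equiv), pyridine, rt, dark
Reagents that add atoms: sulfur trioxide–pyridine complex, O=S(=O)([O-])[n+]1ccccc1
Why: O-Sulfation of the only free hydroxyl with the sulfur trioxide–pyridine complex is a mild sulfate monoester formation that polyenes tolerate.

Step 19
Reactants: 31 pyridinium tris-silyl carotenyl sulfate
Product: 33 (2R,3R,2'R,3'R)-β,β-carotene-2,3,2',3'-tetrol 3'-(hydrogen sulfate) (CNP0229621.3), via triol pyridinium sulfate 32 (not isolated)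
Conditions: HF·pyridine, pyridine, THF, 0 °C to rt, dark; then Dowex 50W-X8 (H+ form), MeOH, 0 °C
Reagents that add atoms: none
Why: Fluoride-mediated desilylation leaves the sulfate monoester intact, and cation exchange replaces pyridinium by a proton to give the hydrogen sulfate as drawn.

**Compound list**

1 | isobutyraldehyde | CC(C)C=O | starting material
2 | pyrrolidine | C1CCNC1 | starting material
3 | 1-(2-methylprop-1-en-1-yl)pyrrolidine | CC(C)=CN1CCCC1 | intermediate
4 | tigloyl chloride, (E)-2-methylbut-2-enoyl chloride | C/C=C(\C)C(=O)Cl | starting material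
5 | 2-methylbuta-1,3-dien-1-one (vinylketene) | C=CC(C)=C=O | intermediate
6 | 2,6,6-trimethyl-5-(pyrrolidin-1-yl)cyclohex-2-en-1-one (amino enone, racemic) | CC1=CCC(N2CCCC2)C(C)(C)C1=O | intermediate
7 | 2,6,6-trimethylcyclohexa-2,4-dien-1-one | CC1=CC=CC(C)(C)C1=O | intermediate
8 | (4S,5R)-4,5-epoxy-2,6,6-trimethylcyclohex-2-en-1-one | O=C1C(C)(C)[C@H]2O[C@H]2C=C1C | intermediate
9 | (4R,5R)-4,5-dihydroxy-2,6,6-trimethylcyclohex-2-en-1-one | O=C1C(C)(C)[C@@H](O)[C@H](O)C=C1C | intermediate
10 | (4R,5R)-4,5-bis(tert-butyldimethylsilyloxy)-2,6,6-trimethylcyclohex-2-en-1-one | O=C1C(C)(C)[C@@H](O[Si](C)(C)C(C)(C)C)[C@H](O[Si](C)(C)C(C)(C)C)C=C1C | intermediate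
11 | lithium (4R,5R)-4,5-bis(tert-butyldimethylsilyloxy)-2,6,6-trimethylcyclohex-1-en-1-olate | CC1=C([O-])C(C)(C)[C@@H](O[Si](C)(C)C(C)(C)C)[C@H](O[Si](C)(C)C(C)(C)C)C1.[Li+] | intermediate
12 | (4R,5R)-4,5-bis(tert-butyldimethylsilyloxy)-2,6,6-trimethylcyclohex-1-en-1-yl trifluoromethanesulfonate | CC1=C(OS(=O)(=O)C(F)(F)F)C(C)(C)[C@@H](O[Si](C)(C)C(C)(C)C)[C@H](O[Si](C)(C)C(C)(C)C)C1 | intermediate
13 | (E)-3-methylpent-2-en-4-yn-1-ol | C#C/C(C)=C/CO | starting material
14 | (2E,4E)-3-methyl-5-(tributylstannyl)penta-2,4-dien-1-ol | CCCC[Sn](CCCC)(CCCC)/C=C/C(C)=C/CO | intermediate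
15 | (2E,4E)-5-[(4R,5R)-4,5-bis(tert-butyldimethylsilyloxy)-2,6,6-trimethylcyclohex-1-en-1-yl]-3-methylpenta-2,4-dien-1-ol | CC1=C(/C=C/C(C)=C/CO)C(C)(C)[C@@H](O[Si](C)(C)C(C)(C)C)[C@H](O[Si](C)(C)C(C)(C)C)C1 | intermediate
16 | ring A C15 allylic bromide | CC1=C(/C=C/C(C)=C/CBr)C(C)(C)[C@@H](O[Si](C)(C)C(C)(C)C)[C@H](O[Si](C)(C)C(C)(C)C)C1 | intermediate
17 | ring A C15 triphenylphosphonium bromide | CC1=C(/C=C/C(C)=C/C[P+](c2ccccc2)(c2ccccc2)c2ccccc2)C(C)(C)[C@@H](O[Si](C)(C)C(C)(C)C)[C@H](O[Si](C)(C)C(C)(C)C)C1.[Br-] | intermediate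
18 | (2E,4E,6E)-2,7-dimethylocta-2,4,6-trienedial | O=C/C(C)=C/C=C/C=C(C)/C=O | starting material
19 | ring A C15 phosphorus ylide | CC1=C(/C=C/C(C)=C/C=P(c2ccccc2)(c2ccccc2)c2ccccc2)C(C)(C)[C@@H](O[Si](C)(C)C(C)(C)C)[C@H](O[Si](C)(C)C(C)(C)C)C1 | intermediate
20 | C25 aldehyde, all-E 13-[(4R,5R)-4,5-bis(tert-butyldimethylsilyloxy)-2,6,6-trimethylcyclohex-1-en-1-yl]-2,7,11-trimethyltrideca-2,4,6,8,10,12-hexaenal | CC1=C(/C=C/C(C)=C/C=C/C(C)=C/C=C/C=C(C)/C=O)C(C)(C)[C@@H](O[Si](C)(C)C(C)(C)C)[C@H](O[Si](C)(C)C(C)(C)C)C1 | intermediate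
21 | (4R,5R)-5-hydroxy-2,6,6-trimethyl-4-(triethylsilyloxy)cyclohex-2-en-1-one | O=C1C(C)(C)[C@@H](O)[C@H](O[Si](CC)(CC)CC)C=C1C | intermediate
22 | (4R,5R)-5-(tert-butyldimethylsilyloxy)-2,6,6-trimethyl-4-(triethylsilyloxy)cyclohex-2-en-1-one | O=C1C(C)(C)[C@@H](O[Si](C)(C)C(C)(C)C)[C@H](O[Si](CC)(CC)CC)C=C1C | intermediate
23 | lithium (4R,5R)-5-(tert-butyldimethylsilyloxy)-2,6,6-trimethyl-4-(triethylsilyloxy)cyclohex-1-en-1-olate | CC1=C([O-])C(C)(C)[C@@H](O[Si](C)(C)C(C)(C)C)[C@H](O[Si](CC)(CC)CC)C1.[Li+] | intermediate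
24 | (4R,5R)-5-(tert-butyldimethylsilyloxy)-2,6,6-trimethyl-4-(triethylsilyloxy)cyclohex-1-en-1-yl trifluoromethanesulfonate | CC1=C(OS(=O)(=O)C(F)(F)F)C(C)(C)[C@@H](O[Si](C)(C)C(C)(C)C)[C@H](O[Si](CC)(CC)CC)C1 | intermediate
25 | (2E,4E)-5-[(4R,5R)-5-(tert-butyldimethylsilyloxy)-2,6,6-trimethyl-4-(triethylsilyloxy)cyclohex-1-en-1-yl]-3-methylpenta-2,4-dien-1-ol | CC1=C(/C=C/C(C)=C/CO)C(C)(C)[C@@H](O[Si](C)(C)C(C)(C)C)[C@H](O[Si](CC)(CC)CC)C1 | intermediate
26 | ring B C15 allylic bromide | CC1=C(/C=C/C(C)=C/CBr)C(C)(C)[C@@H](O[Si](C)(C)C(C)(C)C)[C@H](O[Si](CC)(CC)CC)C1 | intermediate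
27 | ring B C15 triphenylphosphonium bromide | CC1=C(/C=C/C(C)=C/C[P+](c2ccccc2)(c2ccccc2)c2ccccc2)C(C)(C)[C@@H](O[Si](C)(C)C(C)(C)C)[C@H](O[Si](CC)(CC)CC)C1.[Br-] | intermediate
28 | ring B C15 phosphorus ylide | CC1=C(/C=C/C(C)=C/C=P(c2ccccc2)(c2ccccc2)c2ccccc2)C(C)(C)[C@@H](O[Si](C)(C)C(C)(C)C)[C@H](O[Si](CC)(CC)CC)C1 | intermediate
29 | (2R,3R,2'R,3'R)-2,3,2'-tris(tert-butyldimethylsilyloxy)-3'-(triethylsilyloxy)-β,β-carotene | CC1=C(/C=C/C(C)=C/C=C/C(C)=C/C=C/C=C(C)/C=C/C=C(C)/C=C/C2=C(C)C[C@@H](O[Si](CC)(CC)CC)[C@H](O[Si](C)(C)C(C)(C)C)C2(C)C)C(C)(C)[C@@H](O[Si](C)(C)C(C)(C)C)[C@H](O[Si](C)(C)C(C)(C)C)C1 | intermediate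
30 | (2R,3R,2'R,3'R)-2,3,2'-tris(tert-butyldimethylsilyloxy)-β,β-caroten-3'-ol | CC1=C(/C=C/C(C)=C/C=C/C(C)=C/C=C/C=C(C)/C=C/C=C(C)/C=C/C2=C(C)C[C@@H](O)[C@H](O[Si](C)(C)C(C)(C)C)C2(C)C)C(C)(C)[C@@H](O[Si](C)(C)C(C)(C)C)[C@H](O[Si](C)(C)C(C)(C)C)C1 | intermediate
31 | pyridinium (2R,3R,2'R,3'R)-2,3,2'-tris(tert-butyldimethylsilyloxy)-β,β-caroten-3'-yl sulfate | CC1=C(/C=C/C(C)=C/C=C/C(C)=C/C=C/C=C(C)/C=C/C=C(C)/C=C/C2=C(C)C[C@@H](OS(=O)(=O)[O-])[C@H](O[Si](C)(C)C(C)(C)C)C2(C)C)C(C)(C)[C@@H](O[Si](C)(C)C(C)(C)C)[C@H](O[Si](C)(C)C(C)(C)C)C1.c1cc[nH+]cc1 | intermediate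
32 | pyridinium (2R,3R,2'R,3'R)-2,3,2'-trihydroxy-β,β-caroten-3'-yl sulfate | CC1=C(/C=C/C(C)=C/C=C/C(C)=C/C=C/C=C(C)/C=C/C=C(C)/C=C/C2=C(C)C[C@@H](OS(=O)(=O)[O-])[C@H](O)C2(C)C)C(C)(C)[C@@H](O)[C@H](O)C1.c1cc[nH+]cc1 | intermediate
33 | (2R,3R,2'R,3'R)-β,β-carotene-2,3,2',3'-tetrol 3'-(hydrogen sulfate), CNP0229621.3 | CC1=C(/C=C/C(C)=C/C=C/C(C)=C/C=C/C=C(C)/C=C/C=C(C)/C=C/C2=C(C)C[C@@H](OS(=O)(=O)O)[C@H](O)C2(C)C)C(C)(C)[C@@H](O)[C@H](O)C1 | target

**Step count and risks**

Total step count: 19.
Longest linear sequence: 13 steps (steps 1–4, 11–15, 16–19; the ring A branch through steps 5, 6, 8, 9, 10 is equally long).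

Steps most likely to fail:

1. Step 2 (proposed new method). What may go wrong: closure of the zwitterion at the α-carbon to a cyclobutanone that does not reopen, conjugate addition of the enamine to the acid chloride, ketene dimerisation, or Diels–Alder dimerisation of the dienone. Fallback (known chemistry): this fallback does not branch from a numbered compound; compounds 3 and 4 are replaced by commercial 2,6-dimethylphenol, which is deprotonated with NaH in toluene to sodium 2,6-dimethylphenolate F1. F1 is C-methylated at the ortho carbon with iodomethane in the non-polar medium (alkylative dearomatisation of a phenolate), the O-methyl ether being removed by distillation. The fallback comes back to the route at compound 7.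

2. Step 3. What may go wrong: poor facial selectivity of oxygen transfer, or competing oxidation of the enone alkene. Fallback: it sets out from compound 7, which is epoxidised without a chiral catalyst (mCPBA, CH2Cl2, 0 °C) to the racemic cis-epoxide F2 and hydrolysed as in step 4 to the racemic trans-diol F3. F3 is resolved by lipase-catalysed acetylation of the C4 hydroxyl (Pseudomonas cepacia lipase, vinyl acetate), which should acylate one enantiomer only. If the (4S,5S)-enantiomer reacts, its acetate F4 is separated and the unreacted diol is compound 9. If the (4R,5R)-enantiomer reacts, its acetate F5 is separated and methanolysed (K2CO3, MeOH) to compound 9. The fallback comes back to the route at compound 9.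

3. Step 8 (the same coupling recurs in step 14). What may go wrong: slow oxidative addition and transmetalation at the hindered tetrasubstituted enol triflate, with reduction of the triflate or homocoupling of the stannane taking over. Fallback: it sets out from compound 12, which is methoxycarbonylated (Pd(OAc)2, dppp, CO, MeOH, Et3N, DMF, 60 °C) to the methyl cyclohexenecarboxylate F6. F6 is reduced with i-Bu2AlH to the allylic alcohol F7 and oxidised with MnO2 to the aldehyde F8. A Horner–Wadsworth–Emmons reaction of F8 with triethyl (E)-3-methyl-4-phosphonobut-2-enoate (LiN(SiMe3)2, THF) gives the ethyl (2E,4E)-dienoate F9, and reduction with i-Bu2AlH gives compound 15, where the fallback comes back to the route.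

**Further compounds**

F1 | step 2 | sodium 2,6-dimethylphenolate | Cc1cccc(C)c1[O-].[Na+]
F2 | step 3 | racemic cis-4,5-epoxy-2,6,6-trimethylcyclohex-2-en-1-one (both enantiomers) | O=C1C(C)(C)[C@H]2O[C@H]2C=C1C.O=C1C(C)(C)[C@@H]2O[C@@H]2C=C1C
F3 | step 3 | racemic trans-4,5-dihydroxy-2,6,6-trimethylcyclohex-2-en-1-one (both enantiomers) | O=C1C(C)(C)[C@@H](O)[C@H](O)C=C1C.O=C1C(C)(C)[C@H](O)[C@@H](O)C=C1C
F4 | step 3 | (4S,5S)-4-acetoxy-5-hydroxy-2,6,6-trimethylcyclohex-2-en-1-one | O=C1C(C)(C)[C@H](O)[C@@H](OC(C)=O)C=C1C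
F5 | step 3 | (4R,5R)-4-acetoxy-5-hydroxy-2,6,6-trimethylcyclohex-2-en-1-one | O=C1C(C)(C)[C@@H](O)[C@H](OC(C)=O)C=C1C
F6 | step 8 | methyl (4R,5R)-4,5-bis(tert-butyldimethylsilyloxy)-2,6,6-trimethylcyclohex-1-ene-1-carboxylate | CC1=C(C(=O)OC)C(C)(C)[C@@H](O[Si](C)(C)C(C)(C)C)[C@H](O[Si](C)(C)C(C)(C)C)C1
F7 | step 8 | [(4R,5R)-4,5-bis(tert-butyldimethylsilyloxy)-2,6,6-trimethylcyclohex-1-en-1-yl]methanol | CC1=C(CO)C(C)(C)[C@@H](O[Si](C)(C)C(C)(C)C)[C@H](O[Si](C)(C)C(C)(C)C)C1
F8 | step 8 | (4R,5R)-4,5-bis(tert-butyldimethylsilyloxy)-2,6,6-trimethylcyclohex-1-ene-1-carbaldehyde | CC1=C(C=O)C(C)(C)[C@@H](O[Si](C)(C)C(C)(C)C)[C@H](O[Si](C)(C)C(C)(C)C)C1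
F9 | step 8 | ethyl (2E,4E)-5-[(4R,5R)-4,5-bis(tert-butyldimethylsilyloxy)-2,6,6-trimethylcyclohex-1-en-1-yl]-3-methylpenta-2,4-dienoate | CC1=C(/C=C/C(C)=C/C(=O)OCC)C(C)(C)[C@@H](O[Si](C)(C)C(C)(C)C)[C@H](O[Si](C)(C)C(C)(C)C)C1
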